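**Retrosynthetic overview**

1. Leoligin ⇒ angelic acid + the C9 primary alcohol (Mitsunobu C–O bond) ⇒ the tetrahydrofuran-3-carbaldehyde (hydride).
2. Feature used: in the tetrahydrofuran (O1, C2, C3, C4, C5), ring carbon C3 carries the exocyclic oxygenated carbon C9 and lies between aryl-bearing C2 and benzyl-bearing C4. C9 is read as a former ring carbinol carbon of a tetrahydropyran, expelled from the ring when its bond to C4 moves over to C3.
3. Key disconnection: ring bond C3–C4 of the tetrahydrofuran ⇒ all-equatorial 2-aryl-5-benzyl-4-hydroxytetrahydropyran-3-yl mesylate (semipinacol contraction, six to five).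
4. That mesylate ⇒ trans-2-aryl-5-benzyltetrahydropyran-4-one (C3 hydroxylation via the kinetic enol silane, mesylation, hydride) ⇒ (S)-2-aryl-2,3-dihydropyran-4-one (reductive benzylation) ⇒ veratraldehyde + 1-methoxy-3-silyloxybutadiene (asymmetric hetero-Diels–Alder).
5. Ring order: the pyran ring is built first (step 1); the tetrahydrofuran arises from it by contraction (step 7).

Key step: step 7

Assumption: the Ti(IV)/(S)-BINOL catalyst is taken to add the diene to the Si face of veratraldehyde, as with simple aromatic aldehydes, giving the (S)-pyranone; if the sense proves opposite, (R)-BINOL is used and nothing else changes.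

**Route**

Step 1
Reactants: 1 veratraldehyde; 2 (E)-1-methoxy-3-(trimethylsilyloxy)buta-1,3-diene
Product: 4 (S)-2-(3,4-dimethoxyphenyl)-2,3-dihydro-4H-pyran-4-one, via silyl aldol adduct 3 (not isolated)
Conditions: (S)-BINOL (20 mol%), Ti(OiPr)4 (10 mol%), 4 Å MS, Et2O, −20 °C; then TFA, CH2Cl2, 0 °C
Reagents that add atoms: none
Why: Ti(IV)–BINOL-catalysed Mukaiyama aldol addition of the siloxydiene to the Si face of the coordinated aldehyde sets C2 (S) under catalyst control, and TFA then closes adduct 3 by oxa-Michael addition with loss of methanol, which together amount to an asymmetric hetero-Diels–Alder reaction.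

Step 2
Reactants: 4 (S)-2-(3,4-dimethoxyphenyl)-2,3-dihydro-4H-pyran-4-one; 5 3,4-dimethoxybenzyl bromide
Product: 8 (2S,5S)-5-(3,4-dimethoxybenzyl)-2-(3,4-dimethoxyphenyl)tetrahydro-4H-pyran-4-one (2,5-trans), via lithium enolate 6 (not isolated), via cis ketone 7 (not isolated)
Conditions: L-Selectride (1.05 equiv), THF, −78 °C; then 5, −78 → 0 °C; then DBU (0.2 equiv), CH2Cl2, rt
Reagents that add atoms: none
Why: Conjugate hydride addition to the vinylogous ester gives the regiodefined enolate 6, which the reactive benzylic bromide alkylates at C5 (reductive alkylation of an enone); axial entry may give cis ketone 7, and DBU epimerises the enolisable C5 so that the 2,5-diequatorial trans ketone is reached under thermodynamic control while C2 is untouched.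

Step 3
Reactants: 8 (2S,5S)-5-(3,4-dimethoxybenzyl)-2-(3,4-dimethoxyphenyl)tetrahydro-4H-pyran-4-one
Product: 9 trimethyl{[(3S,6S)-3-(3,4-dimethoxybenzyl)-6-(3,4-dimethoxyphenyl)-3,6-dihydro-2H-pyran-4-yl]oxy}silane (enol double bond towards the aryl-bearing carbon)
Conditions: LDA, TMSCl (in situ quench), THF, −78 °C; Et3N, pentane work-up
Reagents that add atoms: chlorotrimethylsilane, C[Si](C)(C)Cl
Why: Kinetic deprotonation by LDA removes a proton from the CH2 at C3 rather than from the benzyl-bearing CH at C5, and the silyl chloride already present traps the enolate as the less substituted silyl enol ether before the β-alkoxy enolate can open the ring; no stereocentre is formed.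

Step 4
Reactants: 9 silyl enol ether
Product: 12 (2R,3R,5S)-5-(3,4-dimethoxybenzyl)-2-(3,4-dimethoxyphenyl)-3-hydroxytetrahydro-4H-pyran-4-one (all substituents equatorial), via silyloxy epoxide 10 (not isolated), via α-silyloxy ketone 11 (not isolated)
Conditions: mCPBA (1.05 equiv), CH2Cl2, −20 → 0 °C; then 1 M HCl, THF, 0 °C
Reagents that add atoms: meta-chloroperbenzoic acid, OOC(=O)c1cccc(Cl)c1
Why: Rubottom oxidation: the peracid epoxidises the electron-rich enol ether on the face opposite the vicinal C2 aryl group, silyl migration opens epoxide 10 to silyloxy ketone 11 and dilute acid frees the alcohol, so that the new C3–OH is trans to aryl and equatorial.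

Step 5
Reactants: 12 hydroxy ketone
Product: 13 (2R,3R,5S)-5-(3,4-dimethoxybenzyl)-2-(3,4-dimethoxyphenyl)-4-oxotetrahydro-2H-pyran-3-yl methanesulfonate
Conditions: MsCl, Et3N, CH2Cl2, −20 °C
Reagents that add atoms: methanesulfonyl chloride, CS(=O)(=O)Cl
Why: Sulfonylation of the secondary alcohol with mesyl chloride and triethylamine occurs at oxygen with retention at C3, and the short cold reaction limits enolisation of the α-sulfonyloxy ketone.

Step 6
Reactants: 13 mesyloxy ketone
Product: 14 (2R,3S,4R,5S)-5-(3,4-dimethoxybenzyl)-2-(3,4-dimethoxyphenyl)-4-hydroxytetrahydro-2H-pyran-3-yl methanesulfonate (aryl, mesylate, hydroxyl and benzyl all equatorial)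
Conditions: NaBH4, CeCl3·7H2O, MeOH–THF, −40 °C
Reagents that add atoms: none
Why: Luche-type borohydride reduction: the small hydride adds axially to the chair ketone flanked by two equatorial substituents and gives the equatorial C4 alcohol trans to the mesylate, while the cold, nearly neutral medium leaves the mesylate in place; any C4 epimer would not harm the route, because its C4–C5 bond is equally antiperiplanar to the equatorial mesylate and C4 ends as the formyl carbon.

Step 7
Reactants: 14 all-equatorial hydroxy mesylate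
Product: 16 (2S,3S,4R)-4-(3,4-dimethoxybenzyl)-2-(3,4-dimethoxyphenyl)tetrahydrofuran-3-carbaldehyde, via potassium alkoxide 15 (not isolated)
Conditions: KHMDS (1.0 equiv), THF, −78 → −20 °C; AcOH then pH 7 buffer at −78 °C; crude product used at once
Reagents that add atoms: none
Why: KHMDS converts 14 into alkoxide 15, in whose all-equatorial chair the C3–OMs bond is antiperiplanar to the ring bond C4–C5; as the C4–O⁻ pair folds down to C=O, C5 moves with its bonding pair from C4 to the back side of C3 and mesylate leaves in a concerted 1,2-alkyl shift. The closest known reaction type is the base-induced semipinacol (pinacol-type) ring contraction of cyclic 1,2-diol monosulfonates with an equatorial leaving group, known for carbocyclic and pyranoid rings. The tetrahydrofuran is closed by ring contraction and not by cyclisation: the new bond C3–C5 (target C3–C4) replaces C4–C5, and the former ring carbon C4 is expelled as the formyl carbon. The new stereocentre (target C3) is fixed stereospecifically by inversion at the mesylate carbon, while the migrating carbon keeps its configuration and C2 is untouched, which places CHO trans to aryl and cis to benzyl. The step needs carbon migration to beat hydride shift, epoxide closure and ring-oxygen participation: the axial C4–H is gauche to the leaving group, epoxide closure would demand the all-axial chair or a twist form of a tetrasubstituted ring, and an anionic push in THF without Lewis acid gives the benzylic C2–O1 bond (also anti to C3–OMs) no reason to ionise. The single equivalent of base is consumed as potassium mesylate, and the cold buffered quench with immediate use in step 8 protects the α-formyl stereocentre from epimerisation.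

Step 8
Reactants: 16 tetrahydrofuran-3-carbaldehyde (crude)
Product: 17 [(2S,3R,4R)-4-(3,4-dimethoxybenzyl)-2-(3,4-dimethoxyphenyl)tetrahydrofuran-3-yl]methanol
Conditions: NaBH4, MeOH, 0 °C
Reagents that add atoms: none
Why: Sodium borohydride reduces the aldehyde chemoselectively at 0 °C without creating a stereocentre, and doing so directly on crude 16 removes the acidic α-formyl hydrogen before C3 can epimerise.

Step 9
Reactants: 17 primary alcohol; 18 angelic acid
Product: 19 leoligin, [(2S,3R,4R)-4-(3,4-dimethoxybenzyl)-2-(3,4-dimethoxyphenyl)tetrahydrofuran-3-yl]methyl (Z)-2-methylbut-2-enoate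
Conditions: PPh3, DIAD, THF, 0 °C → rt
Reagents that add atoms: none
Why: Mitsunobu esterification activates the primary alcohol as an alkoxyphosphonium ion that the angelate anion displaces at the CH2 carbon, so the acid is never turned into an acylating agent and the Z to E (angelate to tiglate) isomerisation seen with acyl-transfer catalysts is avoided; no stereocentre is touched.

**Compound list**

1 | veratraldehyde (3,4-dimethoxybenzaldehyde) | COc1ccc(C=O)cc1OC | starting material
2 | (E)-1-methoxy-3-(trimethylsilyloxy)buta-1,3-diene | CO/C=C/C(=C)O[Si](C)(C)C | starting material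
3 | (S,E)-5-(3,4-dimethoxyphenyl)-1-methoxy-5-(trimethylsilyloxy)pent-1-en-3-one (silyl aldol adduct) | CO/C=C/C(=O)C[C@H](O[Si](C)(C)C)c1ccc(OC)c(OC)c1 | intermediate
4 | (S)-2-(3,4-dimethoxyphenyl)-2,3-dihydro-4H-pyran-4-one | O=C1C=CO[C@H](c2ccc(OC)c(OC)c2)C1 | intermediate
5 | 3,4-dimethoxybenzyl bromide | COc1ccc(CBr)cc1OC | starting material
6 | lithium (S)-2-(3,4-dimethoxyphenyl)-3,6-dihydro-2H-pyran-4-olate | [Li]OC1=CCO[C@H](c2ccc(OC)c(OC)c2)C1 | intermediate
7 | (2S,5R)-5-(3,4-dimethoxybenzyl)-2-(3,4-dimethoxyphenyl)tetrahydro-4H-pyran-4-one (2,5-cis) | C1O[C@H](c2ccc(OC)c(OC)c2)CC(=O)[C@@H]1Cc1ccc(OC)c(OC)c1 | intermediate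
8 | (2S,5S)-5-(3,4-dimethoxybenzyl)-2-(3,4-dimethoxyphenyl)tetrahydro-4H-pyran-4-one (2,5-trans) | C1O[C@H](c2ccc(OC)c(OC)c2)CC(=O)[C@H]1Cc1ccc(OC)c(OC)c1 | intermediate
9 | trimethyl{[(3S,6S)-3-(3,4-dimethoxybenzyl)-6-(3,4-dimethoxyphenyl)-3,6-dihydro-2H-pyran-4-yl]oxy}silane | C1O[C@H](c2ccc(OC)c(OC)c2)C=C(O[Si](C)(C)C)[C@H]1Cc1ccc(OC)c(OC)c1 | intermediate
10 | 3,4-epoxide of 9 (4-trimethylsilyloxy; oxirane oxygen anti to the C2 aryl group, syn to the C5 benzyl group) | C1O[C@H](c2ccc(OC)c(OC)c2)[C@H]2O[C@@]2(O[Si](C)(C)C)[C@H]1Cc1ccc(OC)c(OC)c1 | intermediate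
11 | (2R,3R,5S)-5-(3,4-dimethoxybenzyl)-2-(3,4-dimethoxyphenyl)-3-(trimethylsilyloxy)tetrahydro-4H-pyran-4-one | C1O[C@H](c2ccc(OC)c(OC)c2)[C@@H](O[Si](C)(C)C)C(=O)[C@H]1Cc1ccc(OC)c(OC)c1 | intermediate
12 | (2R,3R,5S)-5-(3,4-dimethoxybenzyl)-2-(3,4-dimethoxyphenyl)-3-hydroxytetrahydro-4H-pyran-4-one | C1O[C@H](c2ccc(OC)c(OC)c2)[C@@H](O)C(=O)[C@H]1Cc1ccc(OC)c(OC)c1 | intermediate
13 | (2R,3R,5S)-5-(3,4-dimethoxybenzyl)-2-(3,4-dimethoxyphenyl)-4-oxotetrahydro-2H-pyran-3-yl methanesulfonate | C1O[C@H](c2ccc(OC)c(OC)c2)[C@@H](OS(C)(=O)=O)C(=O)[C@H]1Cc1ccc(OC)c(OC)c1 | intermediate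
14 | (2R,3S,4R,5S)-5-(3,4-dimethoxybenzyl)-2-(3,4-dimethoxyphenyl)-4-hydroxytetrahydro-2H-pyran-3-yl methanesulfonate (all-equatorial) | C1O[C@H](c2ccc(OC)c(OC)c2)[C@@H](OS(C)(=O)=O)[C@H](O)[C@H]1Cc1ccc(OC)c(OC)c1 | intermediate
15 | potassium alkoxide of 14 | C1O[C@H](c2ccc(OC)c(OC)c2)[C@@H](OS(C)(=O)=O)[C@H](O[K])[C@H]1Cc1ccc(OC)c(OC)c1 | intermediate
16 | (2S,3S,4R)-4-(3,4-dimethoxybenzyl)-2-(3,4-dimethoxyphenyl)tetrahydrofuran-3-carbaldehyde | C1O[C@H](c2ccc(OC)c(OC)c2)[C@@H](C=O)[C@H]1Cc1ccc(OC)c(OC)c1 | intermediate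
17 | [(2S,3R,4R)-4-(3,4-dimethoxybenzyl)-2-(3,4-dimethoxyphenyl)tetrahydrofuran-3-yl]methanol | OC[C@H]1[C@@H](Cc2ccc(OC)c(OC)c2)CO[C@@H]1c1ccc(OC)c(OC)c1 | intermediate
18 | angelic acid, (Z)-2-methylbut-2-enoic acid | C/C=C(/C)C(=O)O | starting material
19 | leoligin | C/C=C(/C)C(=O)OC[C@H]1[C@@H](Cc2ccc(OC)c(OC)c2)CO[C@@H]1c1ccc(OC)c(OC)c1 | target

Total step count: 9. Longest linear sequence: 9 steps (from 1 to 19).

**Steps most likely to fail**

Step 7. The alkoxide may reach a twist conformer and displace the mesylate to an epoxide. The ring oxygen may assist ionisation and open the benzylic C–O bond. The formyl-bearing stereocentre may epimerise before the quench. The fallback sets out from 8 and comes back at 17; it makes the same C5-to-C3 ring contraction as a Wolff rearrangement. The kinetic lithium enolate of 8 (LiHMDS, THF, −78 °C) is acylated with 2,2,2-trifluoroethyl trifluoroacetate to the 3-trifluoroacetyl ketone F1. Detrifluoroacetylative diazo transfer (MsN3, Et3N, MeCN) should give the 3-diazo-4-ketone F2. Irradiation in methanol should contract the ring through the ketene to the methyl tetrahydrofuran-3-carboxylate F3. Its C3 is then set by protonation rather than stereospecifically; brief NaOMe/MeOH equilibration is expected to favour the ester trans to the aryl group. LiAlH4 in THF then gives 17.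

Step 4. Facial selectivity of the epoxidation may be poor, because the two allylic substituents of 9 sit on opposite faces. The acid by-product may also return the enol silane to 8 before it is oxidised. The fallback sets out from 4 and comes back at 12; it oxygenates C3 while the aryl group is the only stereocontrol element. Enone 4 is silylated at oxygen (TBSOTf, Et3N, CH2Cl2, 0 °C) to the cross-conjugated silyl dienol ether F4. Rubottom oxidation with dimethyldioxirane (acetone, −40 °C, silyl transfer to the new oxygen) should give the trans 3-silyloxy enone F5. Conjugate reduction, benzylation with 5 and DBU equilibration (conditions of step 2) should give the all-equatorial silyloxy ketone F6. HF·pyridine in THF then frees 12.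

Step 2. Proton exchange between enolate and product may cause polyalkylation or alkylation at C3. Some 1,2-reduction may compete. The C5 equilibration may stall short of the trans isomer. The fallback sets out from 4 and comes back at 8; it separates C–C bond formation from the hydride addition. Enone 4 is iodinated at the α-carbon (I2, pyridine, CH2Cl2) to the 5-iodo enone F7. Negishi coupling with (3,4-dimethoxybenzyl)zinc bromide F8 (from 5, Zn dust, LiCl, THF; Pd(PPh3)4 cat.) should give the 5-benzyl enone F9. L-Selectride at −78 °C with a protic quench, followed by DBU equilibration, gives 8.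

**Further compounds**

F1 | step 7 | 3-trifluoroacetyl derivative of 8, drawn as its ring enol (C2 and C5 as in 8) | OC1=C(C(=O)C(F)(F)F)[C@@H](c2ccc(OC)c(OC)c2)OC[C@@H]1Cc1ccc(OC)c(OC)c1
F2 | step 7 | (2R,5S)-3-diazo-5-(3,4-dimethoxybenzyl)-2-(3,4-dimethoxyphenyl)tetrahydro-4H-pyran-4-one | C1O[C@H](c2ccc(OC)c(OC)c2)C(=[N+]=[N-])C(=O)[C@H]1Cc1ccc(OC)c(OC)c1
F3 | step 7 | methyl (2S,3S,4R)-4-(3,4-dimethoxybenzyl)-2-(3,4-dimethoxyphenyl)tetrahydrofuran-3-carboxylate | COC(=O)[C@H]1[C@@H](Cc2ccc(OC)c(OC)c2)CO[C@@H]1c1ccc(OC)c(OC)c1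
F4 | step 4 | (S)-tert-butyl{[2-(3,4-dimethoxyphenyl)-2H-pyran-4-yl]oxy}dimethylsilane | C1=CC(O[Si](C)(C)C(C)(C)C)=C[C@@H](c2ccc(OC)c(OC)c2)O1
F5 | step 4 | (2R,3R)-3-[(tert-butyldimethylsilyl)oxy]-2-(3,4-dimethoxyphenyl)-2,3-dihydro-4H-pyran-4-one | C1=CC(=O)[C@H](O[Si](C)(C)C(C)(C)C)[C@@H](c2ccc(OC)c(OC)c2)O1
F6 | step 4 | (2R,3R,5S)-3-[(tert-butyldimethylsilyl)oxy]-5-(3,4-dimethoxybenzyl)-2-(3,4-dimethoxyphenyl)tetrahydro-4H-pyran-4-one | C1O[C@H](c2ccc(OC)c(OC)c2)[C@@H](O[Si](C)(C)C(C)(C)C)C(=O)[C@H]1Cc1ccc(OC)c(OC)c1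
F7 | step 2 | (S)-2-(3,4-dimethoxyphenyl)-5-iodo-2,3-dihydro-4H-pyran-4-one | O=C1C(I)=CO[C@H](c2ccc(OC)c(OC)c2)C1
F8 | step 2 | (3,4-dimethoxybenzyl)zinc bromide | COc1ccc(C[Zn]Br)cc1OC
F9 | step 2 | (S)-5-(3,4-dimethoxybenzyl)-2-(3,4-dimethoxyphenyl)-2,3-dihydro-4H-pyran-4-one | O=C1C(Cc2ccc(OC)c(OC)c2)=CO[C@H](c2ccc(OC)c(OC)c2)C1
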